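**Strategy.** Ring A (C4a, C5, C6, C7, C8, C8a) is fully oxygenated: para oxygens at C5 (free OH) and C8 (OMe) flank the vicinal methoxy carbons C6 and C7. C5–C8 and all four oxygens can therefore come from dimethyl squarate. A C6-lithiated 2-aryl-4-silyloxy-dihydropyran (rings B and C) is added to the squarate (C8–C8a bond) and the alkoxide is methylated. Heating this 4-methoxy-4-(dihydropyranyl)cyclobutenone opens it to a dienylketene that electrocyclises onto the enol ether carbon. This forms C4a–C5 and closes ring A with C5–OH free and C8–OMe in place. Oxidation-level adjustment of ring C and cleavage of two isopropyl ethers finish the route.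

Key step: step 8

Assumption: all chiral compounds are racemic; each SMILES shows one enantiomer to convey relative configuration, unspecified centres are mixtures, and no stereocentre survives in the achiral target. Ar = 3,5-diisopropoxy-4-methoxyphenyl; TIPS = triisopropylsilyl.

**Step 1**
Reactants: 1 methyl 3,5-dihydroxy-4-methoxybenzoate
Product: 2 methyl 3,5-diisopropoxy-4-methoxybenzoate
Conditions: 2-bromopropane, K2CO3, DMF, 70 °C
Reagents that add atoms: 2-bromopropane, CC(C)Br
Why: Williamson ether synthesis on both phenols; isopropyl ethers are chosen because they tolerate tert-butyllithium and are later cleaved by BCl3 without loss of methyl ethers.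

**Step 2**
Reactants: 2 methyl 3,5-diisopropoxy-4-methoxybenzoate
Product: 3 (3,5-diisopropoxy-4-methoxyphenyl)methanol
Conditions: LiAlH4, THF, 0 °C → rt
Reagents that add atoms: none
Why: Hydride reduction of an aryl ester to the benzylic alcohol, with the aryl ethers inert.

**Step 3**
Reactants: 3 (3,5-diisopropoxy-4-methoxyphenyl)methanol
Product: 4 3,5-diisopropoxy-4-methoxybenzaldehyde
Conditions: MnO2, CH2Cl2, rt
Reagents that add atoms: none
Why: Heterogeneous MnO2 oxidation of an electron-rich benzylic alcohol, which should stop cleanly at the aldehyde.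

**Step 4**
Reactants: 4 3,5-diisopropoxy-4-methoxybenzaldehyde; 5 trans-1-methoxy-3-(trimethylsilyloxy)buta-1,3-diene
Product: 7 rac-2-Ar-2,3-dihydro-4H-pyran-4-one, via silyl enol ether cycloadduct 6 (not isolated)
Conditions: ZnCl2, THF, rt; then TFA, CH2Cl2, rt
Reagents that add atoms: none
Why: Lewis acid-promoted hetero-Diels–Alder reaction (aldehyde oxygen to the methoxy-bearing diene terminus), then acid-induced loss of the silyl group and methanol to the vinylogous ester; the C2 stereocentre forms as a racemate because no chiral controller is present.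

**Step 5**
Reactants: 7 rac-2-Ar-2,3-dihydro-4H-pyran-4-one
Product: 8 rac-cis-2-Ar-3,4-dihydro-2H-pyran-4-ol
Conditions: NaBH4, CeCl3·7H2O, MeOH, −78 → −20 °C
Reagents that add atoms: none
Why: Luche reduction gives clean 1,2-addition to the vinylogous ester carbonyl; axial hydride delivery on the half-chair with the aryl group pseudo-equatorial should give mainly the cis alcohol, and the C4 configuration is immaterial because C4 later becomes a carbonyl.

**Step 6**
Reactants: 8 rac-cis-2-Ar-3,4-dihydro-2H-pyran-4-ol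
Product: 9 rac-cis-2-Ar-4-(TIPS-oxy)-3,4-dihydro-2H-pyran
Conditions: TIPSCl, imidazole, DMF, rt
Reagents that add atoms: triisopropylsilyl chloride, CC(C)[Si](Cl)(C(C)C)C(C)C
Why: Silylation of the secondary allylic alcohol under non-acidic conditions that avoid Ferrier-type ionisation; the TIPS group has no acidic Si–CH3 protons and tolerates tert-butyllithium.

**Step 7**
Reactants: 9 rac-cis-2-Ar-4-(TIPS-oxy)-3,4-dihydro-2H-pyran; 10 dimethyl squarate
Product: 13 2,3,4-trimethoxy-4-[cis-2-Ar-4-(TIPS-oxy)-3,4-dihydro-2H-pyran-6-yl]cyclobut-2-enone (racemic; epimer mixture at the quaternary carbon), via C6-lithiated dihydropyran 11 (not isolated), via lithium alkoxide adduct 12 (not isolated)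
Conditions: t-BuLi, THF, −78 → 0 °C; cannulate into 10, THF, −78 °C; MeOTf, −78 → 0 °C
Reagents that add atoms: methyl trifluoromethanesulfonate, COS(=O)(=O)C(F)(F)F
Why: Kinetic deprotonation of the enol ether C6–H (alpha to the ring oxygen) of a silylated glycal-type dihydropyran, 1,2-addition of the vinyllithium to one squarate carbonyl and O-methylation of the tertiary lithium alkoxide; the quaternary centre forms without control, which is harmless because it becomes aromatic C8.

**Step 8**
Reactants: 13 2,3,4-trimethoxy-4-[cis-2-Ar-4-(TIPS-oxy)-3,4-dihydro-2H-pyran-6-yl]cyclobut-2-enone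
Product: 16 rac-cis-2-Ar-6,7,8-trimethoxy-4-(TIPS-oxy)chroman-5-ol, via dienylketene 14 (not isolated), via cyclohexadienone 15 (not isolated)
Conditions: toluene (degassed), 110 °C
Reagents that add atoms: none
Why: On heating, the cyclobutenone undergoes a four-electron conrotatory opening that breaks the bond between the carbonyl carbon and the quaternary carbon; the donor methoxy group on the quaternary carbon rotates outward, so the dihydropyranyl group ends up cis to the ketene in 14. A thermal six-electron disrotatory electrocyclisation then joins the ketene carbon to the enol ether beta-carbon of the dihydropyran (the C4a–C5 bond), closing ring A as cyclohexadienone 15, which tautomerises irreversibly to the phenol. This is the Moore rearrangement of a 4-alkenyl-4-alkoxycyclobutenone, the closest known reaction type being the ring expansion of squarate adducts of lithiated enol ethers to monoprotected hydroquinones. No lasting stereocentre is created: C4a of 15 is lost on aromatisation, the quaternary cyclobutenone centre disappears, and C2 and C4 are untouched. The selectivity needed is the placement of the free hydroxyl: the methylated tertiary carbon is the one bonded to the oxygen-bearing alkene carbon (future C8a) and so becomes C8–OMe, while the ketene carbonyl can only become C5–OH, and the outward preference of the methoxy group secures the geometry required for closure.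

**Step 9**
Reactants: 16 rac-cis-2-Ar-6,7,8-trimethoxy-4-(TIPS-oxy)chroman-5-ol
Product: 17 rac-cis-2-Ar-6,7,8-trimethoxychroman-4,5-diol
Conditions: Bu4NF, AcOH, THF, rt (argon)
Reagents that add atoms: none
Why: Fluoride cleavage of the benzylic silyl ether, buffered with acetic acid so that the electron-rich phenol is not held as its oxidation-prone phenoxide.

**Step 10**
Reactants: 17 rac-cis-2-Ar-6,7,8-trimethoxychroman-4,5-diol
Product: 18 rac-2-Ar-5-hydroxy-6,7,8-trimethoxychroman-4-one
Conditions: MnO2, CH2Cl2, rt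
Reagents that add atoms: none
Why: MnO2 oxidation of the benzylic C4 alcohol to the aryl ketone, which is stabilised by the C5–OH to C4=O hydrogen bond, while the fully substituted ring A offers no site for phenolic coupling.

**Step 11**
Reactants: 18 rac-2-Ar-5-hydroxy-6,7,8-trimethoxychroman-4-one
Product: 19 2-Ar-5-hydroxy-6,7,8-trimethoxy-4H-chromen-4-one
Conditions: I2 (cat.), DMSO, 120 °C
Reagents that add atoms: none
Why: Iodine-catalysed dehydrogenation of a flavanone to a flavone with DMSO as terminal oxidant, which removes the last stereocentre at C2.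

**Step 12**
Reactants: 19 2-Ar-5-hydroxy-6,7,8-trimethoxy-4H-chromen-4-one
Product: 20 Gardenin E
Conditions: BCl3, CH2Cl2, −78 → 0 °C; then H2O
Reagents that add atoms: none
Why: Lewis acid dealkylation in which BCl3 ionises the secondary O–isopropyl bonds at low temperature while aryl methyl ethers survive; the C5 oxygen is already free, so no chelation-driven demethylation is needed.

**Compound list**

1 | methyl 3,5-dihydroxy-4-methoxybenzoate | COC(=O)c1cc(O)c(OC)c(O)c1 | starting material
2 | methyl 3,5-diisopropoxy-4-methoxybenzoate | COC(=O)c1cc(OC(C)C)c(OC)c(OC(C)C)c1 | intermediate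
3 | (3,5-diisopropoxy-4-methoxyphenyl)methanol | OCc1cc(OC(C)C)c(OC)c(OC(C)C)c1 | intermediate
4 | 3,5-diisopropoxy-4-methoxybenzaldehyde | O=Cc1cc(OC(C)C)c(OC)c(OC(C)C)c1 | intermediate
5 | trans-1-methoxy-3-(trimethylsilyloxy)buta-1,3-diene | CO/C=C/C(=C)O[Si](C)(C)C | starting material
6 | 2-(3,5-diisopropoxy-4-methoxyphenyl)-6-methoxy-4-(trimethylsilyloxy)-3,6-dihydro-2H-pyran (racemic; mixture at the acetal carbon) | COC1C=C(O[Si](C)(C)C)C[C@H](O1)c1cc(OC(C)C)c(OC)c(OC(C)C)c1 | intermediate (not isolated)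
7 | rac-2-(3,5-diisopropoxy-4-methoxyphenyl)-2,3-dihydro-4H-pyran-4-one | O=C1C=CO[C@@H](C1)c1cc(OC(C)C)c(OC)c(OC(C)C)c1 | intermediate
8 | rac-cis-2-(3,5-diisopropoxy-4-methoxyphenyl)-3,4-dihydro-2H-pyran-4-ol | O[C@@H]1C=CO[C@@H](C1)c1cc(OC(C)C)c(OC)c(OC(C)C)c1 | intermediate
9 | rac-cis-2-(3,5-diisopropoxy-4-methoxyphenyl)-4-(triisopropylsilyloxy)-3,4-dihydro-2H-pyran | CC(C)[Si](C(C)C)(C(C)C)O[C@@H]1C=CO[C@@H](C1)c1cc(OC(C)C)c(OC)c(OC(C)C)c1 | intermediate
10 | dimethyl squarate (3,4-dimethoxycyclobut-3-ene-1,2-dione) | COC1=C(OC)C(=O)C1=O | starting material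
11 | rac-cis-2-(3,5-diisopropoxy-4-methoxyphenyl)-6-lithio-4-(triisopropylsilyloxy)-3,4-dihydro-2H-pyran | CC(C)[Si](C(C)C)(C(C)C)O[C@@H]1C=C([Li])O[C@@H](C1)c1cc(OC(C)C)c(OC)c(OC(C)C)c1 | intermediate (not isolated)
12 | lithium alkoxide of 4-hydroxy-2,3-dimethoxy-4-[cis-2-(3,5-diisopropoxy-4-methoxyphenyl)-4-(triisopropylsilyloxy)-3,4-dihydro-2H-pyran-6-yl]cyclobut-2-enone (racemic; epimer mixture) | CC(C)[Si](C(C)C)(C(C)C)O[C@@H]1C=C(O[C@@H](C1)c2cc(OC(C)C)c(OC)c(OC(C)C)c2)C3(O[Li])C(OC)=C(OC)C3=O | intermediate (not isolated)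
13 | 2,3,4-trimethoxy-4-[cis-2-(3,5-diisopropoxy-4-methoxyphenyl)-4-(triisopropylsilyloxy)-3,4-dihydro-2H-pyran-6-yl]cyclobut-2-enone (racemic; epimer mixture at the quaternary carbon) | CC(C)[Si](C(C)C)(C(C)C)O[C@@H]1C=C(O[C@@H](C1)c2cc(OC(C)C)c(OC)c(OC(C)C)c2)C3(OC)C(OC)=C(OC)C3=O | intermediate (key-step precursor)
14 | (3Z)-2,3,4-trimethoxy-4-[cis-2-(3,5-diisopropoxy-4-methoxyphenyl)-4-(triisopropylsilyloxy)-3,4-dihydro-2H-pyran-6-yl]buta-1,3-dien-1-one (racemic) | CC(C)[Si](C(C)C)(C(C)C)O[C@@H]1C=C(O[C@@H](C1)c2cc(OC(C)C)c(OC)c(OC(C)C)c2)/C(OC)=C(OC)\C(OC)=C=O | intermediate (not isolated)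
15 | cis-2-(3,5-diisopropoxy-4-methoxyphenyl)-6,7,8-trimethoxy-4-(triisopropylsilyloxy)-2,3,4,4a-tetrahydro-5H-chromen-5-one (racemic; C4a unspecified) | CC(C)[Si](C(C)C)(C(C)C)O[C@@H]1C2C(=O)C(OC)=C(OC)C(OC)=C2O[C@@H](C1)c3cc(OC(C)C)c(OC)c(OC(C)C)c3 | intermediate (not isolated)
16 | rac-cis-2-(3,5-diisopropoxy-4-methoxyphenyl)-6,7,8-trimethoxy-4-(triisopropylsilyloxy)chroman-5-ol | CC(C)[Si](C(C)C)(C(C)C)O[C@@H]1c2c(O)c(OC)c(OC)c(OC)c2O[C@@H](C1)c3cc(OC(C)C)c(OC)c(OC(C)C)c3 | intermediate (key-step product)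
17 | rac-cis-2-(3,5-diisopropoxy-4-methoxyphenyl)-6,7,8-trimethoxychroman-4,5-diol | O[C@@H]1c2c(O)c(OC)c(OC)c(OC)c2O[C@@H](C1)c3cc(OC(C)C)c(OC)c(OC(C)C)c3 | intermediate
18 | rac-2-(3,5-diisopropoxy-4-methoxyphenyl)-5-hydroxy-6,7,8-trimethoxychroman-4-one | O=C1c2c(O)c(OC)c(OC)c(OC)c2O[C@@H](C1)c3cc(OC(C)C)c(OC)c(OC(C)C)c3 | intermediate
19 | 2-(3,5-diisopropoxy-4-methoxyphenyl)-5-hydroxy-6,7,8-trimethoxy-4H-chromen-4-one | COc1c(OC(C)C)cc(cc1OC(C)C)-c1cc(=O)c2c(O)c(OC)c(OC)c(OC)c2o1 | intermediate
20 | Gardenin E, 2-(3,5-dihydroxy-4-methoxyphenyl)-5-hydroxy-6,7,8-trimethoxy-4H-chromen-4-one | COc1c(O)cc(-c2cc(=O)c3c(O)c(OC)c(OC)c(OC)c3o2)cc1O | target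

**Totals.** Total step count: 12. Longest linear sequence: 12 steps (1 to 20); 5 and 10 are purchased and enter at steps 4 and 7.

**Steps most likely to fail**

1. **Step 7.** Deprotonation may occur at the benzylic C2–H or on ring B instead of at the enol ether C6–H, and the wrong anion or residual tert-butyllithium may then add to the squarate. Fallback, setting out from 9: addition of benzenesulfinic acid across the enol ether (PhSO2H, CH2Cl2, rt) should give the anomeric sulfone F1. Its C6–H, now flanked by sulfonyl and oxygen, should be removed selectively by n-BuLi at −78 °C. Addition to 10 with MeOTf quench should give the sulfonyl cyclobutenone F2. Gentle warming with iPr2NEt should expel benzenesulfinic acid towards C5 and rejoin the route at 13.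

2. **Step 8.** At the temperature of ring opening, the benzylic silyloxy group ortho to the new phenol may be lost (silanol elimination through an ortho-quinone methide), or the electron-rich phenol may be air-oxidised. Fallback, setting out from 13: HF·pyridine (THF, 0 °C) should give allylic alcohol F3, and MnO2 (CH2Cl2) should oxidise it to the vinylogous ester F4. Heating F4 in toluene should deliver the hydrogen-bonded flavanone directly by the same ring expansion, with no benzylic leaving group. The route is rejoined at 18, and steps 9 and 10 fall away.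

3. **Step 10.** Oxidation of the para-methoxyphenol ring A towards a quinone may compete with oxidation of the C4 alcohol. Fallback, setting out from 16: the phenol is masked first (MOMCl, iPr2NEt, CH2Cl2) as methoxymethyl ether F5. Bu4NF (THF) should give alcohol F6, and Dess–Martin periodinane (NaHCO3, CH2Cl2) should give ketone F7. HCl in MeOH should remove the acetal and rejoin the route at 18.

**Further compounds**

F1 | step 7 | rac-2-(3,5-diisopropoxy-4-methoxyphenyl)-6-(phenylsulfonyl)-4-(triisopropylsilyloxy)tetrahydro-2H-pyran (2,4-cis; both C6 epimers) | CC(C)[Si](C(C)C)(C(C)C)O[C@@H]1CC(O[C@@H](C1)c2cc(OC(C)C)c(OC)c(OC(C)C)c2)S(=O)(=O)c3ccccc3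
F2 | step 7 | 2,3,4-trimethoxy-4-[6-(3,5-diisopropoxy-4-methoxyphenyl)-2-(phenylsulfonyl)-4-(triisopropylsilyloxy)tetrahydro-2H-pyran-2-yl]cyclobut-2-enone (racemic; diastereomer mixture) | CC(C)[Si](C(C)C)(C(C)C)O[C@@H]1CC(O[C@@H](C1)c2cc(OC(C)C)c(OC)c(OC(C)C)c2)(S(=O)(=O)c3ccccc3)C4(OC)C(OC)=C(OC)C4=O
F3 | step 8 | 4-[cis-2-(3,5-diisopropoxy-4-methoxyphenyl)-4-hydroxy-3,4-dihydro-2H-pyran-6-yl]-2,3,4-trimethoxycyclobut-2-enone (racemic; epimer mixture) | O[C@@H]1C=C(O[C@@H](C1)c2cc(OC(C)C)c(OC)c(OC(C)C)c2)C3(OC)C(OC)=C(OC)C3=O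
F4 | step 8 | 2-(3,5-diisopropoxy-4-methoxyphenyl)-6-(1,2,3-trimethoxy-4-oxocyclobut-2-en-1-yl)-2,3-dihydro-4H-pyran-4-one (racemic; epimer mixture) | O=C1C=C(O[C@@H](C1)c2cc(OC(C)C)c(OC)c(OC(C)C)c2)C3(OC)C(OC)=C(OC)C3=O
F5 | step 10 | rac-cis-2-(3,5-diisopropoxy-4-methoxyphenyl)-6,7,8-trimethoxy-5-(methoxymethoxy)-4-(triisopropylsilyloxy)chromane | CC(C)[Si](C(C)C)(C(C)C)O[C@@H]1c2c(OCOC)c(OC)c(OC)c(OC)c2O[C@@H](C1)c3cc(OC(C)C)c(OC)c(OC(C)C)c3
F6 | step 10 | rac-cis-2-(3,5-diisopropoxy-4-methoxyphenyl)-6,7,8-trimethoxy-5-(methoxymethoxy)chroman-4-ol | O[C@@H]1c2c(OCOC)c(OC)c(OC)c(OC)c2O[C@@H](C1)c3cc(OC(C)C)c(OC)c(OC(C)C)c3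
F7 | step 10 | rac-2-(3,5-diisopropoxy-4-methoxyphenyl)-6,7,8-trimethoxy-5-(methoxymethoxy)chroman-4-one | O=C1c2c(OCOC)c(OC)c(OC)c(OC)c2O[C@@H](C1)c3cc(OC(C)C)c(OC)c(OC(C)C)c3
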